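**Retrosynthetic overview**

1. Numbering as in longipinane: C1 ketone, C2=C3(Me), cyclobutane C4–C5–C11–C10, C6 (CMe2), C7 (methacrylate), C8 (CH2), C9 (angelate). The O9 angelate is attached late, and the C1(=O)–C2=C3 enone is unmasked last from a silyl-protected C1 carbinol.
2. The seven-membered ring C4–C5–C6–C7–C8–C9–C10 is closed last, at C7–C8: ring-closing aldol of a C10 acetyl group (C9, C8) onto a C5–C6Me2–C7HO aldehyde, run in one flask with an Evans–Tishchenko reduction by methacrolein (sets C7 and C9, puts the methacrylate on O7).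
3. Feature that makes this possible: C5 and C10 are the two one-carbon bridges of the bicyclo[3.1.1]heptane, i.e. opposite corners of the cyclobutane, and their arms both point away from the C1–C3 bridge (cis-1,3, roughly 3 Å apart); C10 and C6 are quaternary, so only C8 can enolize and C7 cannot.
4. The C5 arm grows from a cyclobutanone carbonyl at C5 (olefination, hydrogenation directed by the C1 hydroxyl, double methylation). Before that, cyclobutane and six-membered ring are formed together by an intramolecular vinylketene–alkene [2+2] cycloaddition of an acyclic dienoic acid.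
5. The (E)-alkene of that acid fixes C10; one carbinol from an asymmetric vinylogous aldol (the future C1) fixes the absolute configuration of C4, C10 and C11. Ring order: cyclobutane + cyclohexane (step 8), then cycloheptane (step 17).

Key step: step 17

Assumption: the sense of induction of the chiral catalyst in step 5 is taken from its behaviour with simple aldehydes; should it be reversed on this substrate, the antipodal catalyst serves. In step 17 whichever catalyst enantiomer delivers the drawn C7 configuration is used.

**Route**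

Step 1
Reactants: 1 3,3-dimethoxybutan-2-one; 2 triethyl phosphonoacetate
Product: 3 ethyl (2E)-4,4-dimethoxy-3-methylpent-2-enoate
Conditions: NaH, THF, 0 °C to reflux
Reagents that add atoms: none
Why: Horner–Wadsworth–Emmons olefination of the methyl ketone should place the bulky ketal carbon trans to the ester, giving the (E)-alkene whose geometry later fixes the quaternary centre C10.

Step 2
Reactants: 3 ethyl (2E)-4,4-dimethoxy-3-methylpent-2-enoate
Product: 4 (2E)-4,4-dimethoxy-3-methylpent-2-en-1-ol
Conditions: i-Bu2AlH, CH2Cl2, −78 °C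
Reagents that add atoms: none
Why: Hydride 1,2-reduction of the conjugated ester gives the allylic alcohol without touching the ketal or the alkene geometry.

Step 3
Reactants: 4 (2E)-4,4-dimethoxy-3-methylpent-2-en-1-ol
Product: 5 (2E)-4,4-dimethoxy-3-methylpent-2-enal
Conditions: MnO2, CH2Cl2, rt
Reagents that add atoms: none
Why: Allylic oxidation with MnO2 stops at the enal under neutral conditions that spare the acid-labile ketal.

Step 4
Reactants: 6 methyl 3-methylbut-2-enoate
Product: 7 silyl dienolate of 6
Conditions: LiN(i-Pr)2, THF, −78 °C; t-BuMe2SiCl, DMPU, −78 °C to rt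
Reagents that add atoms: tert-butyldimethylsilyl chloride, CC(C)(C)[Si](C)(C)Cl
Why: γ-Deprotonation of the senecioate and O-silylation (silyl ketene acetal formation) give the dienolate needed for the vinylogous aldol.

Step 5
Reactants: 5 (2E)-4,4-dimethoxy-3-methylpent-2-enal; 7 silyl dienolate
Product: 8 methyl (2E,5S,6E)-5-hydroxy-8,8-dimethoxy-3,7-dimethylnona-2,6-dienoate
Conditions: SiCl4, (S,S)-Denmark bisphosphoramide (5 mol %), i-Pr2NEt (10 mol %), CH2Cl2, −78 °C; aq. NaHCO3
Reagents that add atoms: none
Why: Catalytic asymmetric vinylogous Mukaiyama aldol addition, in which the dienolate attacks through its γ-carbon and the chiral Lewis-base-bound silyl cation selects the aldehyde face, should set the (5S) carbinol (the future C1), while the low temperature and amine buffer protect the ketal.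

Step 6
Reactants: 8 hydroxy dienoate
Product: 9 methyl (2E,5S,6E)-5-[(tert-butyldimethylsilyl)oxy]-8,8-dimethoxy-3,7-dimethylnona-2,6-dienoate
Conditions: t-BuMe2SiCl, imidazole, DMF, rt
Reagents that add atoms: tert-butyldimethylsilyl chloride, CC(C)(C)[Si](C)(C)Cl
Why: Silylation of the secondary allylic alcohol masks it for ketene generation and makes it the bulky group that later controls the facial selectivity.

Step 7
Reactants: 9 silyloxy dienoate
Product: 10 (2E,5S,6E)-5-[(tert-butyldimethylsilyl)oxy]-8,8-dimethoxy-3,7-dimethylnona-2,6-dienoic acid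
Conditions: LiOH, THF/MeOH/H2O, rt; AcOH to pH 5
Reagents that add atoms: lithium hydroxide, [Li+].[OH-]
Why: Saponification of the methyl ester with a buffered work-up gives the acid while silyl ether and ketal survive.

Step 8
Reactants: 10 silyloxy dienoic acid
Product: 12 bicyclo[3.1.1]heptan-6-one (cyclobutanone), via vinylketene 11 (not isolated)
Conditions: 2-chloro-1-methylpyridinium iodide, Et3N, toluene, reflux, slow addition at high dilution
Reagents that add atoms: none
Why: Intramolecular vinylketene–alkene [2+2] cycloaddition: the activated acid is dehydrated to the vinylketene, whose carbonyl carbon bonds to the alkene CH while the ring closes at the carbon that best carries positive charge, so the bridged bicyclo[3.1.1]heptan-6-one (cyclobutane and six-membered ring at once) should form; the (E)-alkene geometry is transferred suprafacially (methyl syn to the three-carbon bridge, future C10), and allylic 1,3-strain at the silyloxy carbon (its hydrogen eclipsing the alkene, the tether attacking opposite to the silyl ether) selects the face and so sets C4 and C11.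

Step 9
Reactants: 12 cyclobutanone; 2 triethyl phosphonoacetate
Product: 13 alkylidene acetate
Conditions: NaH, THF, 0 °C to reflux
Reagents that add atoms: none
Why: Horner–Wadsworth–Emmons olefination of the strained, non-enolizable cyclobutanone attaches the two-carbon stub of the C5 arm; either alkene geometry serves because the next step saturates it.

Step 10
Reactants: 13 alkylidene acetate
Product: 14 hydroxy alkylidene acetate
Conditions: Bu4NF, THF, 0 °C to rt
Reagents that add atoms: none
Why: Fluoride desilylation frees the C1 hydroxyl, which is needed as the directing group, under non-acidic conditions that keep the ketal.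

Step 11
Reactants: 14 hydroxy alkylidene acetate
Product: 15 saturated hydroxy ester
Conditions: [Ir(cod)(PCy3)(py)]PF6 (10 mol %), H2 (1–4 atm), CH2Cl2, rt
Reagents that add atoms: none
Why: Hydroxyl-directed homogeneous hydrogenation: the iridium centre binds the C1 hydroxyl, which lies over the upper face of the exocyclic alkylidene, so hydrogen is delivered to C5 from that face and the acetate arm is pushed to the lower face, cis to the ketal arm on C10; the methylidene is reduced in the same operation from the same side, giving a C3 centre that is erased in step 20.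

Step 12
Reactants: 15 saturated hydroxy ester
Product: 16 silyl ether of 15
Conditions: t-BuMe2SiCl, imidazole, DMF, 40 °C
Reagents that add atoms: tert-butyldimethylsilyl chloride, CC(C)(C)[Si](C)(C)Cl
Why: Re-silylation under basic conditions blocks the C1 oxygen through the enolate, hydride, oxidation and acylation steps that follow.

Step 13
Reactants: 16 silyl ether ester
Product: 18 gem-dimethyl ester, via monomethyl ester 17 (not isolated)
Conditions: LiN(i-Pr)2, THF, −78 °C, then MeI; repeated in the same flask with LiN(i-Pr)2, DMPU, MeI, −78 to 0 °C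
Reagents that add atoms: iodomethane, CI
Why: Two successive ester enolate alkylations build the quaternary carbon C6; no other position in the molecule is acidic and the enolate has no leaving group in the β-position.

Step 14
Reactants: 18 gem-dimethyl ester
Product: 19 neopentyl alcohol
Conditions: i-Bu2AlH, CH2Cl2, −78 to 0 °C
Reagents that add atoms: none
Why: Hydride reduction of the hindered ester to the primary alcohol leaves silyl ether and ketal intact.

Step 15
Reactants: 19 neopentyl alcohol
Product: 20 neopentyl aldehyde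
Conditions: Dess–Martin periodinane, pyridine, CH2Cl2, rt
Reagents that add atoms: none
Why: Buffered Dess–Martin oxidation gives the aldehyde (C7), which cannot enolize and is therefore configurationally and chemically robust.

Step 16
Reactants: 20 neopentyl aldehyde
Product: 21 keto-aldehyde
Conditions: PPTS, acetone/H2O, 40 °C
Reagents that add atoms: water, O
Why: Mild acid-catalysed hydrolysis of the dimethyl ketal releases the acetyl group (C9, C8) while the secondary silyl ether survives.

Step 17
Reactants: 21 keto-aldehyde; 22 methacrolein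
Product: 24 hydroxy methacrylate, via aldol 23 (not isolated)
Conditions: LaLi3(binaphthoxide)3 (20 mol %, the enantiomer that delivers 23), THF (0.02 M), −20 °C; then methacrolein (6 equiv), SmI2 (30 mol %), −10 °C
Reagents that add atoms: none
Why: Proposed new method: the heterobimetallic binaphthoxide, acting as Brønsted base and Lewis acid, enolizes the acetyl group and delivers C8 to the aldehyde carbon C7 in a 7-(enolendo)-exo-trig aldol addition that closes the seven-membered ring; the closest known reactions are the intermolecular direct aldol addition of methyl ketones to α,α-disubstituted aldehydes under this catalyst and the SmI2-catalysed Evans–Tishchenko reduction of β-hydroxy ketones, here combined in one flask on a ring-closing case. Closure is favoured because the two arms sit on C10 and C5, opposite corners of the cyclobutane, on the same face and roughly 3 Å apart, and chemoselectivity is secured because C10 and C6 are quaternary (only C8 can enolize, C7 cannot) and C1 is a silyl ether. C7 is set by the catalyst, since the lower face of the bicycle is nearly mirror-symmetric and offers no bias of its own; the catalyst enantiomer is chosen to give the (7R)-aldolate. C9 is then set 1,3-anti by intramolecular hydride transfer from the samarium-bound hemiacetal of methacrolein through a chair six-membered transition state. The same hydride shift leaves the methacryloyl group on O7 and a free hydroxyl on C9, so the two oxygens are told apart without protecting groups. The step needs the aldolate to be trapped before retro-aldol or dehydration, which the low temperature and the excess of aldehyde should secure.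

Step 18
Reactants: 24 hydroxy methacrylate; 25 angelic acid
Product: 27 silyl-protected diester, via mixed anhydride 26 (not isolated)
Conditions: 2,4,6-trichlorobenzoyl chloride, Et3N, toluene, rt; then 24, toluene, 80 °C
Reagents that add atoms: none
Why: Yamaguchi-type esterification through the preformed angelic 2,4,6-trichlorobenzoic mixed anhydride without a nucleophilic catalyst is the established way to acylate hindered secondary alcohols while keeping the (Z)-geometry.

Step 19
Reactants: 27 silyl-protected diester
Product: 28 C1 alcohol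
Conditions: HF·pyridine, pyridine/THF, 0 °C to rt
Reagents that add atoms: none
Why: Buffered fluoride desilylation frees the C1 hydroxyl without touching the two unsaturated esters.

Step 20
Reactants: 28 C1 alcohol
Product: 30 target, via saturated ketone 29 (not isolated)
Conditions: IBX, DMSO, rt; then IBX·4-methoxypyridine N-oxide, DMSO, rt to 40 °C
Reagents that add atoms: none
Why: IBX oxidation of the alcohol to the ketone and IBX-mediated α,β-dehydrogenation: enolization is only possible toward C2 because C11 is a bridgehead, so the C2=C3 enone should form and the temporary C3 stereocentre disappears.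

**Compound list**

1 | 3,3-dimethoxybutan-2-one | CC(=O)C(C)(OC)OC | starting material
2 | triethyl phosphonoacetate | CCOC(=O)CP(=O)(OCC)OCC | starting material
3 | ethyl (2E)-4,4-dimethoxy-3-methylpent-2-enoate | CCOC(=O)/C=C(\C)C(C)(OC)OC | intermediate
4 | (2E)-4,4-dimethoxy-3-methylpent-2-en-1-ol | OC/C=C(\C)C(C)(OC)OC | intermediate
5 | (2E)-4,4-dimethoxy-3-methylpent-2-enal | O=C/C=C(\C)C(C)(OC)OC | intermediate
6 | methyl 3-methylbut-2-enoate | COC(=O)C=C(C)C | starting material
7 | tert-butyl[(1-methoxy-3-methylbuta-1,3-dien-1-yl)oxy]dimethylsilane (ketene acetal geometry not controlled) | COC(O[Si](C)(C)C(C)(C)C)=CC(C)=C | intermediate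
8 | methyl (2E,5S,6E)-5-hydroxy-8,8-dimethoxy-3,7-dimethylnona-2,6-dienoate | COC(=O)/C=C(\C)C[C@H](O)/C=C(\C)C(C)(OC)OC | intermediate
9 | methyl (2E,5S,6E)-5-[(tert-butyldimethylsilyl)oxy]-8,8-dimethoxy-3,7-dimethylnona-2,6-dienoate | COC(=O)/C=C(\C)C[C@H](O[Si](C)(C)C(C)(C)C)/C=C(\C)C(C)(OC)OC | intermediate
10 | (2E,5S,6E)-5-[(tert-butyldimethylsilyl)oxy]-8,8-dimethoxy-3,7-dimethylnona-2,6-dienoic acid | OC(=O)/C=C(\C)C[C@H](O[Si](C)(C)C(C)(C)C)/C=C(\C)C(C)(OC)OC | intermediate
11 | (5S,6E)-5-[(tert-butyldimethylsilyl)oxy]-8,8-dimethoxy-7-methyl-3-methylidenenona-1,6-dien-1-one (vinylketene) | O=C=CC(=C)C[C@H](O[Si](C)(C)C(C)(C)C)/C=C(\C)C(C)(OC)OC | intermediate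
12 | 7-(1,1-dimethoxyethyl)-7-methyl-2-methylidene-4-[(tert-butyldimethylsilyl)oxy]bicyclo[3.1.1]heptan-6-one; silyloxy group trans to C7, 7-methyl syn to the C2–C4 bridge | C=C1C[C@H](O[Si](C)(C)C(C)(C)C)[C@@H]2C(=O)[C@H]1[C@@]2(C)C(C)(OC)OC | intermediate
13 | ethyl 2-{7-(1,1-dimethoxyethyl)-7-methyl-2-methylidene-4-[(tert-butyldimethylsilyl)oxy]bicyclo[3.1.1]heptan-6-ylidene}acetate (either alkene geometry) | C=C1C[C@H](O[Si](C)(C)C(C)(C)C)[C@@H]2C(=CC(=O)OCC)[C@H]1[C@@]2(C)C(C)(OC)OC | intermediate
14 | ethyl 2-[7-(1,1-dimethoxyethyl)-4-hydroxy-7-methyl-2-methylidenebicyclo[3.1.1]heptan-6-ylidene]acetate | C=C1C[C@H](O)[C@@H]2C(=CC(=O)OCC)[C@H]1[C@@]2(C)C(C)(OC)OC | intermediate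
15 | ethyl 2-[7-(1,1-dimethoxyethyl)-4-hydroxy-2,7-dimethylbicyclo[3.1.1]heptan-6-yl]acetate; acetate arm on C6 and ketal arm on C7 both anti to the C2–C4 bridge, 2-methyl cis to C7 | C[C@H]1C[C@H](O)[C@@H]2[C@@H](CC(=O)OCC)[C@H]1[C@@]2(C)C(C)(OC)OC | intermediate
16 | tert-butyldimethylsilyl ether of 15 | C[C@H]1C[C@H](O[Si](C)(C)C(C)(C)C)[C@@H]2[C@@H](CC(=O)OCC)[C@H]1[C@@]2(C)C(C)(OC)OC | intermediate
17 | ethyl 2-{7-(1,1-dimethoxyethyl)-2,7-dimethyl-4-[(tert-butyldimethylsilyl)oxy]bicyclo[3.1.1]heptan-6-yl}propanoate (both epimers at the α-carbon) | C[C@H]1C[C@H](O[Si](C)(C)C(C)(C)C)[C@@H]2[C@@H](C(C)C(=O)OCC)[C@H]1[C@@]2(C)C(C)(OC)OC | intermediate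
18 | ethyl 2-{7-(1,1-dimethoxyethyl)-2,7-dimethyl-4-[(tert-butyldimethylsilyl)oxy]bicyclo[3.1.1]heptan-6-yl}-2-methylpropanoate | C[C@H]1C[C@H](O[Si](C)(C)C(C)(C)C)[C@@H]2[C@@H](C(C)(C)C(=O)OCC)[C@H]1[C@@]2(C)C(C)(OC)OC | intermediate
19 | 2-{7-(1,1-dimethoxyethyl)-2,7-dimethyl-4-[(tert-butyldimethylsilyl)oxy]bicyclo[3.1.1]heptan-6-yl}-2-methylpropan-1-ol | C[C@H]1C[C@H](O[Si](C)(C)C(C)(C)C)[C@@H]2[C@@H](C(C)(C)CO)[C@H]1[C@@]2(C)C(C)(OC)OC | intermediate
20 | 2-{7-(1,1-dimethoxyethyl)-2,7-dimethyl-4-[(tert-butyldimethylsilyl)oxy]bicyclo[3.1.1]heptan-6-yl}-2-methylpropanal | C[C@H]1C[C@H](O[Si](C)(C)C(C)(C)C)[C@@H]2[C@@H](C(C)(C)C=O)[C@H]1[C@@]2(C)C(C)(OC)OC | intermediate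
21 | 2-{7-acetyl-2,7-dimethyl-4-[(tert-butyldimethylsilyl)oxy]bicyclo[3.1.1]heptan-6-yl}-2-methylpropanal (keto-aldehyde; acetyl and aldehyde arms cis-1,3 on the cyclobutane) | C[C@H]1C[C@H](O[Si](C)(C)C(C)(C)C)[C@@H]2[C@@H](C(C)(C)C=O)[C@H]1[C@@]2(C)C(C)=O | intermediate
22 | methacrolein | C=C(C)C=O | starting material
23 | (7R)-1-[(tert-butyldimethylsilyl)oxy]-7-hydroxylongipinan-9-one | O[C@@H]1CC(=O)[C@@]2(C)[C@@H]3[C@@H](O[Si](C)(C)C(C)(C)C)C[C@H](C)[C@H]2[C@@H]3C1(C)C | intermediate
24 | (7R,9R)-1-[(tert-butyldimethylsilyl)oxy]-9-hydroxylongipinan-7-yl 2-methylprop-2-enoate | C=C(C)C(=O)O[C@@H]1C[C@@H](O)[C@@]2(C)[C@@H]3[C@@H](O[Si](C)(C)C(C)(C)C)C[C@H](C)[C@H]2[C@@H]3C1(C)C | intermediate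
25 | angelic acid, (2Z)-2-methylbut-2-enoic acid | C/C=C(/C)C(=O)O | starting material
26 | (2Z)-2-methylbut-2-enoic 2,4,6-trichlorobenzoic anhydride | C/C=C(/C)C(=O)OC(=O)c1c(Cl)cc(Cl)cc1Cl | intermediate
27 | (7R,9R)-1-[(tert-butyldimethylsilyl)oxy]-7-(methacryloyloxy)longipinan-9-yl (2Z)-2-methylbut-2-enoate | C=C(C)C(=O)O[C@@H]1C[C@@H](OC(=O)/C(C)=C\C)[C@@]2(C)[C@@H]3[C@@H](O[Si](C)(C)C(C)(C)C)C[C@H](C)[C@H]2[C@@H]3C1(C)C | intermediate
28 | (7R,9R)-1-hydroxy-7-(methacryloyloxy)longipinan-9-yl (2Z)-2-methylbut-2-enoate | C=C(C)C(=O)O[C@@H]1C[C@@H](OC(=O)/C(C)=C\C)[C@@]2(C)[C@@H]3[C@@H](O)C[C@H](C)[C@H]2[C@@H]3C1(C)C | intermediate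
29 | (7R,9R)-7-(methacryloyloxy)-1-oxolongipinan-9-yl (2Z)-2-methylbut-2-enoate | C=C(C)C(=O)O[C@@H]1C[C@@H](OC(=O)/C(C)=C\C)[C@@]2(C)[C@@H]3C(=O)C[C@H](C)[C@H]2[C@@H]3C1(C)C | intermediate
30 | (4R,5S,7R,9R,10R,11R)-7-(methacryloyloxy)-1-oxolongipin-2-en-9-yl (2Z)-2-methylbut-2-enoate | C=C(C)C(=O)O[C@@H]1C[C@@H](OC(=O)/C(C)=C\C)[C@@]2(C)[C@@H]3C(=O)C=C(C)[C@H]2[C@@H]3C1(C)C | target

**Step count and risks**

Total step count: 20. Longest linear sequence: 19 (steps 1–3 and 5–20; step 4 is a one-step side branch).

Steps most likely to fail: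

Step 17. The aldolate may revert by retro-aldol or dehydrate before the hydride shift, the catalyst may be mismatched with the substrate so that facial selectivity at C7 is poor, and methacrolein may oligomerize under the basic first stage. The fallback uses known reactions and separates ring closure from stereocontrol. It sets out from 21: base-mediated intramolecular aldol condensation (t-BuOK, t-BuOH, 40 °C) should give the cycloheptenone 1-[(tert-butyldimethylsilyl)oxy]longipin-7-en-9-one F1. Asymmetric conjugate borylation with a chiral copper catalyst (CuCl, NaOt-Bu, a Josiphos ligand, B2pin2, MeOH, THF) then puts boron on C7 under reagent control to give the β-boryl ketone F2. Oxidation in the same flask (NaBO3·4H2O) gives aldol 23, now isolated. Evans–Tishchenko reduction of 23 (SmI2 cat., methacrolein, THF, −10 °C) comes back to the route at 24.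

Step 8. The alkene is deactivated by the allylic silyloxy and ketal groups, so cycloaddition may be slow and ketene dimerization, oligomerization or loss of silanol may take over. The fallback replaces the ketene by a more electrophilic keteniminium ion and sets out from 9. Deconjugation (LiN(i-Pr)2, HMPA, THF, −78 °C; AcOH quench) should give the β,γ-unsaturated ester F3. Aminolysis with Me2NMgCl gives the N,N-dimethylamide F4. Tf2O and 2,6-di-tert-butylpyridine in 1,2-dichloroethane (0 to 60 °C) generate the keteniminium triflate F5, which should undergo the same bridged [2+2] cycloaddition to the cyclobutaniminium triflate F6. Aqueous NaHCO3 hydrolysis comes back to the route at 12.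

Step 20. Dehydrogenation may be incomplete or unselective, the angelate may isomerize to the tiglate, or the methacrylate may polymerize at the temperature the iodine reagent needs. The fallback separates oxidation from dehydrogenation and sets out from 28. Dess–Martin oxidation gives ketone 29, now isolated. Soft enolization (TMSOTf, Et3N, CH2Cl2, 0 °C), possible only toward C2, gives the trimethylsilyl enol ether F7. Saegusa–Ito oxidation (Pd(OAc)2, MeCN, rt) comes back to the route at 30.

Further compounds
F1 | step 17 | 1-[(tert-butyldimethylsilyl)oxy]longipin-7-en-9-one | C1=CC(=O)[C@@]2(C)[C@@H]3[C@@H](O[Si](C)(C)C(C)(C)C)C[C@H](C)[C@H]2[C@@H]3C1(C)C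
F2 | step 17 | 1-[(tert-butyldimethylsilyl)oxy]-7-(4,4,5,5-tetramethyl-1,3,2-dioxaborolan-2-yl)longipinan-9-one (boron on the face that becomes the 7R alcohol) | CC1(C)OB(OC1(C)C)[C@@H]2CC(=O)[C@@]3(C)[C@@H]4[C@@H](O[Si](C)(C)C(C)(C)C)C[C@H](C)[C@H]3[C@@H]4C2(C)C
F3 | step 8 | methyl (5S,6E)-5-[(tert-butyldimethylsilyl)oxy]-8,8-dimethoxy-7-methyl-3-methylidenenon-6-enoate | COC(=O)CC(=C)C[C@H](O[Si](C)(C)C(C)(C)C)/C=C(\C)C(C)(OC)OC
F4 | step 8 | (5S,6E)-5-[(tert-butyldimethylsilyl)oxy]-8,8-dimethoxy-N,N,7-trimethyl-3-methylidenenon-6-enamide | CN(C)C(=O)CC(=C)C[C@H](O[Si](C)(C)C(C)(C)C)/C=C(\C)C(C)(OC)OC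
F5 | step 8 | keteniminium triflate derived from F4 | C[N+](C)=C=CC(=C)C[C@H](O[Si](C)(C)C(C)(C)C)/C=C(\C)C(C)(OC)OC.[O-]S(=O)(=O)C(F)(F)F
F6 | step 8 | N,N-dimethyl cyclobutaniminium triflate corresponding to ketone 12 | C=C1C[C@H](O[Si](C)(C)C(C)(C)C)[C@@H]2C(=[N+](C)C)[C@H]1[C@@]2(C)C(C)(OC)OC.[O-]S(=O)(=O)C(F)(F)F
F7 | step 20 | trimethylsilyl enol ether (C1–C2) of ketone 29 | C=C(C)C(=O)O[C@@H]1C[C@@H](OC(=O)/C(C)=C\C)[C@@]2(C)[C@@H]3C(O[Si](C)(C)C)=C[C@H](C)[C@H]2[C@@H]3C1(C)C
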